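## Analysis of the target

Plakortone N is a cis-fused tetrahydrofuro[3,2-b]furan-2(3H)-one. A γ-lactone (O1, C2, C3, C3a, C6a) and a tetrahydrofuran (C3a, O4, C5, C6, C6a) share the C3a–C6a bond, and C5 carries a methyl group and an unbranched twelve-carbon chain (C1'–C12') ending in a 4-hydroxyphenyl ring. There are three stereocentres, all S: the tertiary ether carbon C3a and the two fully substituted carbinol carbons C5 and C6a, each bearing a methyl group. A 5/5 fusion can only be cis, so C3a follows from C6a. The independent relationship is C5 to C6a, with the C5 methyl on the face of the lactone ring and the chain on the face of the C6a methyl. The sensitive points are the lactone (a β-alkoxy ester that can open by retro-oxa-Michael reaction under strong base), the two tertiary C–O bonds (ionisable under acid) and the phenol (to be masked against organometallic reagents). The difficulty is the pair of tetrasubstituted C–O centres in a 1,3-relationship across C6; at C5 the two carbon substituents, methyl and a long chain, differ too little near the centre for open-chain stereocontrol. The strategy rests on C5 and C6a both being C(CH3)–O carbons flanking the methylene C6. If C3a is joined to C1', the atoms C6a–C6–C5–C1'–C3a form a cyclopentene with the two oxygens cis, a cis-1,4-dimethylcyclopent-2-ene-1,4-diol whose alkene carbons are C3a and C1'. In that ring the C5/C6a relationship is a plain cis/trans question and the chain is absent; the diol core is meso, so the absolute configuration lies only in which oxygen becomes O1 and which O4.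

## Retrosynthetic reasoning

The last operation forms no skeletal bond. Target 17 comes from 16 by catalytic hydrogenation, which saturates C1'=C2' and frees the phenol from its benzyl ether together. The benzyl group is chosen for the phenol for that reason.

Compound 16 is cut at O4–C3a. This is the one ring bond that can form only in the correct sense: the C5 oxygen is tethered through C6 to C6a and can reach C3a only on the face that gives the cis fusion. The forward reaction is fluoride removal of the silyl group from 14; the tertiary alkoxide 15 then adds to the β-carbon of the butenolide. C3a therefore needs no reagent control.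

Compound 14 is cut at its two alkenes, C3=C3a in the butenolide and C1'=C2' in the chain. Rejoining C3a to C1' gives cyclopentene acrylate 8, and the chain becomes the simple terminal alkene 12. Cutting here places both quaternary carbinol carbons in one small ring before the chain exists, so methyl and chain on C5 are never distinguished by a reagent. The forward reaction has a ruthenium alkylidene open the ring of 8, close the lactone onto the acrylate (via 13) and couple the liberated vinyl group with 12, losing a two-carbon alkene as gas.

Compound 8 is cut at the ester C–O bond into tertiary alcohol 6 and acid chloride 7. Because the two oxygens of 6 differ only in their substituents, an O-to-O shift of the silyl or acyl group would give the mirror image. The acylation must therefore avoid a free alkoxide.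

Compound 6 is cut at the C6a–CH3 bond, giving enone 5. The forward reaction is addition of a methyl organometallic to the carbonyl on the face opposite the silyloxy group, which places the new hydroxyl cis to it. The silyl group must already be present; without it the two carbinol carbons would be mirror images and the chirality would be lost.

Enone 5 is traced through 4, 3 and 2 to the commercial enone 1. The C5 carbinol is made first, by methyl addition to the carbonyl of 1 anti to its silyloxy group (2). The original stereocentre is then given up: desilylation (3), oxidation of the secondary allylic alcohol (4) and silylation of the tertiary alcohol (5). The chirality of 1 is thus relayed to a quaternary carbon that later steps cannot epimerise.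

Alkene 12 is cut at the benzylic sp3–sp3 bond into bromide 9 (as its Grignard reagent 11) and benzylic chloride 10. Both are commercial, and the copper-catalysed coupling tolerates the terminal alkene and the benzyl ether.

## Alternatives that were turned down

Alternative 1: The C5–C6 bond is cut. The forward key step is decomposition of the α-alkoxy diazoketone A2 by Rh2(OAc)4; the carbenoid carbon C6 inserts into the tertiary C5–H bond next to O4 and closes the 3-oxotetrahydrofuran A1.
- For it: the C–H bond is activated by the ether oxygen, the transition state is five-membered, and insertion proceeds with retention. C5 therefore derives from an easily made secondary carbinol. On predictability of the key bond formation this alternative is at least as strong as the chosen route, since it does not depend on a reversible metathesis.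
- Against it: A2 needs an ether between two stereogenic secondary carbons, which is hard to make without eroding either. A1 still lacks the C6a methyl and the lactone. Methyl addition to its enolisable α-alkoxy ketone must be face-selective, must spare the tert-butyl ester, and must not epimerise C3a, which sits next to the carbonyl. Two independent sources of chirality and a diazo transfer are needed.
- Comparison: the chosen route sets both quaternary centres on a rigid ring from one chiral starting material, C3a needs no control, and the sequence should be shorter.

Alternative 2: Three bonds are cut at once (C6a–C3a, C3–C2, C2–O1). The forward key step is a hetero-Pauson–Khand reaction in which the divalent titanium complex (EBTHI)Ti(CO)2 couples the methyl ketone of A4 with its tethered vinyl ether and CO, giving the benzyl ether A3 of the target directly.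
- For it: on step economy and convergence it is clearly stronger than the chosen route. Both rings and two stereocentres arise in one step, one hydrogenolysis from the target.
- Against it: such titanium cyclocarbonylations are established for aryl ketones with simple alkenes, not for enolisable aliphatic methyl ketones with an enol ether partner. In the oxatitanacycle the ring oxygen O4 would sit β to titanium, which invites β-alkoxide elimination. A4 is a β-alkoxy ketone that can lose its vinyloxy group by E1cB elimination. The existing C5 centre (methyl against chain) cannot steer the new centres, so the chiral catalyst must, with an unknown matched or mismatched case. The tertiary vinyl ether of A4 is itself hard to make.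
- Comparison: the chosen route is longer, but every elementary step belongs to a known reaction class and the C5/C6a relationship is fixed by a ring, not by a catalyst.

Alternative 3: The C3–C3a and O1–C6a bonds are cut. The forward key step converts the C6 acetate A6 into its silyl ketene acetal (LiN(iPr)2, Me3SiCl), which undergoes Ireland–Claisen rearrangement to form C3–C3a. Iodine then closes the lactone at C6a to give iodolactone A5.
- For it: the [3,3] shift transfers chirality from C6 to C3a suprafacially and is well known for furanoid enol-ether esters. The iodolactonisation is regio- and stereospecific. In stereospecificity at C3a and C6a it equals the chosen route.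
- Against it: A6 is a cyclic enol ether with an allylic acetate and ionises easily to an oxocarbenium ion. The quaternary C5 centre must be made beforehand by other means, and C6 must be set relative to it across the same methyl/chain ambiguity. The iodine is installed only to be removed reductively, which adds a step.
- Comparison: the chosen route carries no throwaway atoms apart from a silyl group and lost ethylene, and solves the C5 problem inside the key construction.

Key step: step 8

## Route

Remark: the C1'=C2' alkene formed in step 8 is expected mainly as the E isomer, which is drawn for 14–16. Its geometry is of no consequence because step 10 saturates it.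

Step 1
Reactants: 1 (S)-4-(tert-butyldimethylsilyloxy)cyclopent-2-en-1-one
Product: 2 (1R,4S)-4-(tert-butyldimethylsilyloxy)-1-methylcyclopent-2-en-1-ol
Conditions: MeLi, Et2O, −78 °C; then H2O
Reagents that add atoms: methyllithium, [Li]C
Why: 1,2-addition of a hard organolithium to the enone; attack anti to the C4 silyloxy group should set C1 (R) with the hydroxyl cis to the silyl ether. The minor trans isomer must be removed by chromatography, because after step 3 it would become the enantiomer of 4.

Step 2
Reactants: 2 (1R,4S)-4-(tert-butyldimethylsilyloxy)-1-methylcyclopent-2-en-1-ol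
Product: 3 (1R,4S)-1-methylcyclopent-2-ene-1,4-diol
Conditions: Bu4NF, THF, 0 °C to rt; direct chromatography
Reagents that add atoms: none
Why: Fluoride cleavage of a silyl ether, driven by the Si–F bond; the water-soluble diol is isolated without aqueous work-up.

Step 3
Reactants: 3 (1R,4S)-1-methylcyclopent-2-ene-1,4-diol
Product: 4 (R)-4-hydroxy-4-methylcyclopent-2-en-1-one
Conditions: MnO2, CH2Cl2, rt
Reagents that add atoms: none
Why: MnO2 oxidises the secondary allylic alcohol and cannot touch the tertiary one; the original stereocentre is erased and the methyl carbinol remains as the only stereocentre.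

Step 4
Reactants: 4 (R)-4-hydroxy-4-methylcyclopent-2-en-1-one
Product: 5 (R)-4-methyl-4-(triethylsilyloxy)cyclopent-2-en-1-one
Conditions: Et3SiOTf, 2,6-lutidine, CH2Cl2, −78 °C
Reagents that add atoms: triethylsilyl trifluoromethanesulfonate, CC[Si](CC)(CC)OS(=O)(=O)C(F)(F)F
Why: Silyl triflate silylation of a hindered tertiary alcohol; it must precede the second methyl addition so that the two carbinol oxygens stay distinguishable.

Step 5
Reactants: 5 (R)-4-methyl-4-(triethylsilyloxy)cyclopent-2-en-1-one
Product: 6 (1S,4R)-1,4-dimethyl-4-(triethylsilyloxy)cyclopent-2-en-1-ol
Conditions: MeLi, Et2O, −78 °C; then pH 7 buffer at −78 °C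
Reagents that add atoms: methyllithium, [Li]C
Why: 1,2-addition to the enone anti to the C–O dipole and the bulk of the silyloxy group should set C1 (S) with the hydroxyl cis to the silyl ether. The cold quench guards against a 1,5 O-to-O silyl shift in the alkoxide, which would give the enantiomer.

Step 6
Reactants: 6 (1S,4R)-1,4-dimethyl-4-(triethylsilyloxy)cyclopent-2-en-1-ol; 7 acryloyl chloride
Product: 8 (1S,4R)-1,4-dimethyl-4-(triethylsilyloxy)cyclopent-2-en-1-yl prop-2-enoate
Conditions: iPr2NEt, DMAP (cat.), CH2Cl2, 0 °C to rt; chromatography on Et3N-washed silica
Reagents that add atoms: none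
Why: Nucleophile-catalysed acylation through the acylpyridinium ion; the alcohol stays neutral, so no alkoxide is available for silyl migration, and the acid-labile tertiary allylic ester is kept buffered.

Step 7
Reactants: 9 11-bromoundec-1-ene; 10 1-(benzyloxy)-4-(chloromethyl)benzene
Product: 12 1-(benzyloxy)-4-(dodec-11-en-1-yl)benzene, via undec-10-enylmagnesium bromide 11 (not isolated)
Conditions: Mg, THF, rt to 40 °C; then 10, Li2CuCl4 (3 mol %), THF, −20 °C to rt
Reagents that add atoms: magnesium, [Mg] (held in 11 only)
Why: Copper-catalysed sp3–sp3 coupling of an alkyl Grignard reagent with a benzylic chloride; the terminal alkene and the benzyl ether are inert.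

Step 8
Reactants: 8 (1S,4R)-1,4-dimethyl-4-(triethylsilyloxy)cyclopent-2-en-1-yl prop-2-enoate; 12 1-(benzyloxy)-4-(dodec-11-en-1-yl)benzene
Product: 14 (5S)-5-[(2R,3E)-14-[4-(benzyloxy)phenyl]-2-methyl-2-(triethylsilyloxy)tetradec-3-en-1-yl]-5-methylfuran-2(5H)-one, via vinyl butenolide 13 (not isolated)
Conditions: RuCl2(=CHPh)(H2IMes)(PCy3) (5 mol %), ethylene (1 atm), CH2Cl2 (0.01 M), 40 °C; then Ar purge, 12 (3 equiv), RuCl2(=CHPh)(H2IMes)(PCy3) (5 mol %), 40 °C
Reagents that add atoms: none
Why: Ethylene converts the benzylidene into Ru=CH2, which adds across the ring alkene of 8; cycloreversion opens the cyclopentene and leaves an alkylidene on C3a or on C1'. The C3a alkylidene closes the five-membered lactone onto the acrylate by ring-closing metathesis at C3=C3a, giving 13 and returning Ru=CH2; the C1' alkylidene can only re-close the cyclopentene or reach the acrylate through a seven-membered ring, so that opening is reversible and drains into the same product. The butenolide alkene is electron-poor, cis-disubstituted and in a ring, should not be re-opened by the catalyst, and so acts as the sink that the weakly strained, doubly blocked cyclopentene alone would not provide. Alkene 12 is held back until 13 has formed, because a terminal alkene and an acrylate cross-couple readily with this catalyst, which would cap the acrylate and waste the chain. In the second stage the vinyl group on the fully substituted C5, which cannot homodimerise, undergoes cross metathesis with excess 12; loss of ethylene forms C1'=C2', expected mainly E. The closest known reaction types are ring-rearrangement metathesis of cycloalkenes bearing a tethered alkene, acrylate ring-closing metathesis to butenolides and cross metathesis of allylic tertiary silyl ethers. No stereocentre is formed, and the quaternary C5 and C6a cannot epimerise. The selectivity needed is closure at C3a and not C1', secured by five- against seven-membered ring size, and cross metathesis at the vinyl group and not the lactone alkene, secured by the inertness of the conjugated ring alkene.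

Step 9
Reactants: 14 (5S)-5-[(2R,3E)-14-[4-(benzyloxy)phenyl]-2-methyl-2-(triethylsilyloxy)tetradec-3-en-1-yl]-5-methylfuran-2(5H)-one
Product: 16 (3aS,5R,6aS)-5-[(1E)-12-[4-(benzyloxy)phenyl]dodec-1-en-1-yl]-5,6a-dimethyltetrahydrofuro[3,2-b]furan-2(3H)-one, via hydroxy butenolide 15 (not isolated)
Conditions: Bu4NF, THF, 0 °C to rt
Reagents that add atoms: none
Why: Fluoride removes the triethylsilyl group and the tertiary alkoxide adds to C3a of the butenolide by 5-exo-trig oxa-Michael addition. The tether through C6 allows only the cis fusion, so C3a (S) is set by C6a; the butenolide has no γ-hydrogen to lose.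

Step 10
Reactants: 16 (3aS,5R,6aS)-5-[(1E)-12-[4-(benzyloxy)phenyl]dodec-1-en-1-yl]-5,6a-dimethyltetrahydrofuro[3,2-b]furan-2(3H)-one
Product: 17 plakortone N, (3aS,5S,6aS)-5-[12-(4-hydroxyphenyl)dodecyl]-5,6a-dimethyltetrahydrofuro[3,2-b]furan-2(3H)-one
Conditions: H2 (1 atm), 10% Pd/C, EtOAc, rt
Reagents that add atoms: none
Why: Heterogeneous hydrogenation saturates C1'=C2' and hydrogenolyses the benzyl ether in one operation. The C5 descriptor changes from R to S only because the chain loses CIP priority on saturation.

## Compound list

1 | (S)-4-(tert-butyldimethylsilyloxy)cyclopent-2-en-1-one | O=C1C=C[C@@H](O[Si](C)(C)C(C)(C)C)C1 | starting material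
2 | (1R,4S)-4-(tert-butyldimethylsilyloxy)-1-methylcyclopent-2-en-1-ol | O[C@@]1(C)C=C[C@@H](O[Si](C)(C)C(C)(C)C)C1 | intermediate
3 | (1R,4S)-1-methylcyclopent-2-ene-1,4-diol | O[C@@]1(C)C=C[C@@H](O)C1 | intermediate
4 | (R)-4-hydroxy-4-methylcyclopent-2-en-1-one | O[C@@]1(C)C=CC(=O)C1 | intermediate
5 | (R)-4-methyl-4-(triethylsilyloxy)cyclopent-2-en-1-one | CC[Si](CC)(CC)O[C@@]1(C)C=CC(=O)C1 | intermediate
6 | (1S,4R)-1,4-dimethyl-4-(triethylsilyloxy)cyclopent-2-en-1-ol | O[C@]1(C)C=C[C@](C)(O[Si](CC)(CC)CC)C1 | intermediate
7 | acryloyl chloride | C=CC(Cl)=O | starting material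
8 | (1S,4R)-1,4-dimethyl-4-(triethylsilyloxy)cyclopent-2-en-1-yl prop-2-enoate | C=CC(=O)O[C@]1(C)C=C[C@](C)(O[Si](CC)(CC)CC)C1 | intermediate
9 | 11-bromoundec-1-ene | C=CCCCCCCCCCBr | starting material
10 | 1-(benzyloxy)-4-(chloromethyl)benzene (4-(benzyloxy)benzyl chloride) | ClCc1ccc(OCc2ccccc2)cc1 | starting material
11 | undec-10-en-1-ylmagnesium bromide | C=CCCCCCCCCC[Mg]Br | intermediate (not isolated)
12 | 1-(benzyloxy)-4-(dodec-11-en-1-yl)benzene | C=CCCCCCCCCCCc1ccc(OCc2ccccc2)cc1 | intermediate
13 | (5S)-5-methyl-5-[(2R)-2-methyl-2-(triethylsilyloxy)but-3-en-1-yl]furan-2(5H)-one | O=C1C=C[C@](C)(C[C@@](C)(O[Si](CC)(CC)CC)C=C)O1 | intermediate (not isolated)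
14 | (5S)-5-[(2R,3E)-14-[4-(benzyloxy)phenyl]-2-methyl-2-(triethylsilyloxy)tetradec-3-en-1-yl]-5-methylfuran-2(5H)-one | O=C1C=C[C@](C)(C[C@@](C)(O[Si](CC)(CC)CC)/C=C/CCCCCCCCCCc2ccc(OCc3ccccc3)cc2)O1 | intermediate
15 | (5S)-5-[(2R,3E)-14-[4-(benzyloxy)phenyl]-2-hydroxy-2-methyltetradec-3-en-1-yl]-5-methylfuran-2(5H)-one | O=C1C=C[C@](C)(C[C@@](C)(O)/C=C/CCCCCCCCCCc2ccc(OCc3ccccc3)cc2)O1 | intermediate (not isolated)
16 | (3aS,5R,6aS)-5-[(1E)-12-[4-(benzyloxy)phenyl]dodec-1-en-1-yl]-5,6a-dimethyltetrahydrofuro[3,2-b]furan-2(3H)-one | C[C@]1(/C=C/CCCCCCCCCCc2ccc(OCc3ccccc3)cc2)C[C@]2(C)OC(=O)C[C@@H]2O1 | intermediate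
17 | plakortone N, (3aS,5S,6aS)-5-[12-(4-hydroxyphenyl)dodecyl]-5,6a-dimethyltetrahydrofuro[3,2-b]furan-2(3H)-one | C[C@]1(CCCCCCCCCCCCc2ccc(O)cc2)C[C@]2(C)OC(=O)C[C@@H]2O1 | target

## Step count and least certain steps

Total: 10 steps. Longest linear sequence: 9 steps (1, 2, 3, 4, 5, 6, 8, 9, 10) from 1; step 7 is a one-step branch.

Step 8 (key step). The ring alkene lies between two fully substituted carbons and has little strain, so metallacyclobutane formation may be slow. The opened diene may re-close to the cyclopentene faster than the C3a alkylidene finds the acrylate, and the catalyst may decay first. In the second stage the vinyl group on a fully substituted carbon cross-couples slowly. Ruthenium hydrides may also move the double bond of 12 along the chain and give chain-shortened products; 1,4-benzoquinone (10 mol %) can be added against this.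

Fallback, setting out from 6 and returning at 13:
- Esterification with 2-(diethoxyphosphoryl)acetic acid (DCC, DMAP, CH2Cl2) would give (1S,4R)-1,4-dimethyl-4-(triethylsilyloxy)cyclopent-2-en-1-yl 2-(diethoxyphosphoryl)acetate F1.
- Ozonolysis (O3, CH2Cl2, −78 °C; Me2S) would open the ring to the dialdehyde (2S,4R)-2,4-dimethyl-1,5-dioxo-4-(triethylsilyloxy)pentan-2-yl 2-(diethoxyphosphoryl)acetate F2, neither of whose aldehydes can enolise.
- Intramolecular Horner–Wadsworth–Emmons reaction (LiCl, iPr2NEt, MeCN) should close the five-membered ring onto the nearer aldehyde and give (2R)-2-methyl-3-[(2S)-2-methyl-5-oxo-2,5-dihydrofuran-2-yl]-2-(triethylsilyloxy)propanal F3.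
- Wittig methylenation (Ph3P=CH2, THF, −78 °C) would give 13, now isolated, which is cross-coupled with 12 as in the second stage of step 8 to reach 14.

Step 5. Methyl and silyloxy on the same carbon may not differ enough, so attack on the silyloxy face could compete and give the trans isomer. The lithium alkoxide could also pass its silyl group to the other oxygen if allowed to warm, which erodes enantiopurity.

Fallback, setting out from 5 and returning at 6:
- Wittig methylenation (Ph3P=CH2, THF) would give triethyl{[(1R)-1-methyl-4-methylidenecyclopent-2-en-1-yl]oxy}silane F4.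
- Epoxidation of the more electron-rich exocyclic alkene (mCPBA, NaHCO3, CH2Cl2, 0 °C) would give (3S,6R)-6-methyl-6-(triethylsilyloxy)-1-oxaspiro[2.4]hept-4-ene F5.
- LiEt3BH (THF, −78 to 0 °C, cold quench) would open the epoxide at its CH2 to give 6.

Here the oxygen, not the methyl group, enters from the more accessible face. The sequence therefore gives the cis compound exactly when reagents prefer the silyloxy face; it does not help if neither face is preferred.

Step 6. Acylation of the hindered tertiary allylic alcohol may be slow. Over long reaction times the substrate may ionise or eliminate to dienes, and the acid chloride may polymerise.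

Fallback, setting out from 5 and returning at 8: MeLi is added as in step 5, and acryloyl chloride 7 is added directly to the cold lithium (1S,4R)-1,4-dimethyl-4-(triethylsilyloxy)cyclopent-2-en-1-olate F6 (−78 to −40 °C). The alkoxide is acylated in the flask and 6 is not isolated.

Step 10. Hydrogenolysis of the allylic tertiary C5–O4 bond on palladium may compete with saturation of the alkene and open the tetrahydrofuran.

Fallback, setting out from 16 and returning at 17: diimide reduction (2-nitrobenzenesulfonyl hydrazide, Et3N, CH2Cl2, rt) would saturate the alkene without a metal surface and give plakortone N benzyl ether F7. Its ether carbon is no longer allylic, and H2 over 10% Pd/C in EtOAc would then remove the benzyl group to give 17.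

## Further compounds

F1 | step 8 | (1S,4R)-1,4-dimethyl-4-(triethylsilyloxy)cyclopent-2-en-1-yl 2-(diethoxyphosphoryl)acetate | CCOP(=O)(OCC)CC(=O)O[C@]1(C)C=C[C@](C)(O[Si](CC)(CC)CC)C1
F2 | step 8 | (2S,4R)-2,4-dimethyl-1,5-dioxo-4-(triethylsilyloxy)pentan-2-yl 2-(diethoxyphosphoryl)acetate | CCOP(=O)(OCC)CC(=O)O[C@](C)(C=O)C[C@@](C)(O[Si](CC)(CC)CC)C=O
F3 | step 8 | (2R)-2-methyl-3-[(2S)-2-methyl-5-oxo-2,5-dihydrofuran-2-yl]-2-(triethylsilyloxy)propanal | O=C1C=C[C@](C)(C[C@@](C)(O[Si](CC)(CC)CC)C=O)O1
F4 | step 5 | triethyl{[(1R)-1-methyl-4-methylidenecyclopent-2-en-1-yl]oxy}silane | C=C1C=C[C@](C)(O[Si](CC)(CC)CC)C1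
F5 | step 5 | (3S,6R)-6-methyl-6-(triethylsilyloxy)-1-oxaspiro[2.4]hept-4-ene | C1O[C@@]12C=C[C@](C)(O[Si](CC)(CC)CC)C2
F6 | step 6 | lithium (1S,4R)-1,4-dimethyl-4-(triethylsilyloxy)cyclopent-2-en-1-olate | [Li+].[O-][C@]1(C)C=C[C@](C)(O[Si](CC)(CC)CC)C1
F7 | step 10 | plakortone N benzyl ether, (3aS,5S,6aS)-5-[12-[4-(benzyloxy)phenyl]dodecyl]-5,6a-dimethyltetrahydrofuro[3,2-b]furan-2(3H)-one | C[C@]1(CCCCCCCCCCCCc2ccc(OCc3ccccc3)cc2)C[C@]2(C)OC(=O)C[C@@H]2O1
A1 | alternative 1 | tert-butyl 2-[5-[12-[4-(benzyloxy)phenyl]dodecyl]-5-methyl-3-oxotetrahydrofuran-2-yl]acetate | C[C@]1(CCCCCCCCCCCCc2ccc(OCc3ccccc3)cc2)CC(=O)[C@H](CC(=O)OC(C)(C)C)O1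
A2 | alternative 1 | tert-butyl 3-({14-[4-(benzyloxy)phenyl]tetradecan-2-yl}oxy)-5-diazo-4-oxopentanoate | C[C@@H](CCCCCCCCCCCCc1ccc(OCc2ccccc2)cc1)O[C@@H](CC(=O)OC(C)(C)C)C(=O)C=[N+]=[N-]
A3 | alternative 2 | plakortone N benzyl ether | C[C@]1(CCCCCCCCCCCCc2ccc(OCc3ccccc3)cc2)C[C@]2(C)OC(=O)C[C@@H]2O1
A4 | alternative 2 | 16-[4-(benzyloxy)phenyl]-4-(ethenyloxy)-4-methylhexadecan-2-one | CC(=O)C[C@@](C)(OC=C)CCCCCCCCCCCCc1ccc(OCc2ccccc2)cc1
A5 | alternative 3 | 5-[12-[4-(benzyloxy)phenyl]dodecyl]-6-iodo-5,6a-dimethyltetrahydrofuro[3,2-b]furan-2(3H)-one | C[C@]1(CCCCCCCCCCCCc2ccc(OCc3ccccc3)cc2)[C@@H](I)[C@]2(C)OC(=O)C[C@@H]2O1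
A6 | alternative 3 | 2-[12-[4-(benzyloxy)phenyl]dodecyl]-2,4-dimethyl-2,3-dihydrofuran-3-yl acetate | C[C@]1(CCCCCCCCCCCCc2ccc(OCc3ccccc3)cc2)[C@H](OC(C)=O)C(C)=CO1
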